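The three flasks have received the same charge once the 40 h feed is over, and that invariant is the place to start, because what differs is how long the charge has been in. A steadily fed portion enters on average at half the feed time. Call the mean time in the flask of the fed reagent, divided by the run time, the age fraction: 0.667 for a fed flask, one for west.

the same everywhere: gas 1.2 mM (held)

| flask | starting material | partner | third reagent | remark | time |
|---|---|---|---|---|---|
| noon | 20 mM | 12 mM | 24 mM | run made earlier |  |
| winter | 20 mM | 6 mM | 24 mM | run made earlier |  |
| south-east | 20 mM | 12.0 mM (fed, over 40 h) | 24.0 mM | all else is in the flask from the start; the feed brings no volume worth counting | 2.5 d |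
| west | 20 mM | 12.0 mM | 24.0 mM | everything together at the start | 2.5 d |
| east | 20 mM (fed, over 40 h) | 12.0 mM | 24.0 mM | all else is in the flask from the start; the feed brings no volume worth counting | 2.5 d |

| noon: time / h | noon: product / % | winter: time / h | winter: product / % |
|---|---|---|---|
| 3.00 | 0.3 | 0.500 | 0.2 |
| 5.00 | 0.6 | 1.50 | 0 |
| 10.0 | 1.7 | 3.00 | 0 |
| 20.0 | 6.1 | 4.00 | 0 |
| 40.0 | 17.3 | 6.00 | 0 |

(standard deviation of a reading: 0.5 percentage points)

- which flask leads in amount of product, in percent of the starting material charged ("all alike" within 1.5 percentage points) (south-east / west / east / all alike)
- how much product is there at the end, in percent of the starting material charged: south-east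
- how much product is there at the end, in percent of the starting material charged: west
- how much product is there at the end, in percent of the starting material charged: east

- at the start none of the gas is in solution

My reckoning: a fed flask should end where an everything-at-start flask stood at 40.0 h. West has the noon charges, and the noon run there reads 17.3%, so I expect that for south-east and for east. West goes on from that point, and noon was still rising, from 6.1% at 20.0 h. So west should lead. The fraction is the same for both fed flasks, so it gives them one value. That needs partner and starting material to count alike, and the winter run, at 0% by 6.00 h, doesn't show that.

The forecast also names west, with 26.5%, but it stands higher than my 17.3% on the fed flasks, at 22% for south-east and 22% for east: “South-east and east come out nearly equal.”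

The flasks give 17.1% in south-east, 27.0% in west and 18.1% in east, so west leads.

    starting material + partner → intermediate A (k = 4.70 M⁻¹ h⁻¹)
    second reagent + intermediate A → intermediate B (k = 13.0 M⁻¹ h⁻¹)
    third reagent + intermediate B → product (k = 14.0 M⁻¹ h⁻¹)
    gas ⇌ second reagent, rate k4*(csat - [second reagent]) (kL = 4.00 h⁻¹)

Read at the age fraction 0.667, noon gave 17.3%; east stands 1.00 percentage point above south-east, less than the margin of 1.5 points. In south-east, the step from starting material and partner to intermediate A had done half of its turnover up to the asked time by 1.21 d, and at 2.50 d intermediate A held 33.5% of the starting material charged, against 17.1% as product. In west, intermediate A held 36.8% at 1.25 d with 11.7% as product, then fell to 28.6% as product reached 27.0%.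

Take south-east with 30 mM of partner. The fraction stays 0.667, so you read noon at 40.0 h and, scaling first order in partner, expect 43.2%. That flask gives 32.7%, with 7.02% of its starting material left.

All runs were computed from invented constants.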